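**Assumption:** the target SMILES has no stereocentre and no stereogenic double bond (the prenyl alkene carries two methyl groups). The compound is therefore achiral and no stereocontrol is needed. Sulfoxide 7 is a transient racemate at sulfur, and that centre disappears in sulfone 8.

## Retrosynthetic overview
1. The target comes from desilylation of its 4'-O-TIPS ether, which is made by 7-O-prenylation of a 5,7-diol in which the 5-OH is masked by chelation to C4=O.
2. The C2–OAr bond is cut back to mono-TIPS hydroquinone and a 2-(methylsulfonyl)chromone (addition–elimination). The sulfone is made before the oxidation-sensitive prenyl group is present.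
3. The sulfone comes from the 2-SMe chromone, which comes from the 4-hydroxychromene-2-thione.
4. The key C2–C3 bond is formed by a Claisen-type condensation of the enolate of 4,6-di-O-benzylphloroacetophenone with CS2.
5. The pyranone is the only ring built, and it closes straight after the C–C bond forms (O-attack, loss of H2S). Both benzene rings are purchased.

## Route

**Step 1**
Reactants: 1 2',4',6'-trihydroxyacetophenone (dried monohydrate)
Product: 2 1-[2,4-bis(benzyloxy)-6-hydroxyphenyl]ethan-1-one
Conditions: BnBr (2.05 equiv), K2CO3 (2.2 equiv), DMF, 60 °C, 3 h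
Reagents that add atoms: benzyl bromide, BrCc1ccccc1
Why: In this Williamson etherification, once the para OH and one ortho OH are benzylated, the last ortho OH is strongly hydrogen-bonded to the acetyl C=O and does not alkylate with two equivalents of halide.

**Step 2 (key C–C bond and ring closure)**
Reactants: 2 1-[2,4-bis(benzyloxy)-6-hydroxyphenyl]ethan-1-one; 3 carbon disulfide
Product: 5 5,7-bis(benzyloxy)-4-hydroxy-2H-chromene-2-thione, via beta-oxodithioic acid 4 (not isolated)
Conditions: KOtBu (3.5 equiv), THF–toluene, 0 °C → rt, 24 h; then 2 M HCl, 0 °C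
Reagents that add atoms: none
Why: In this Claisen-type condensation the potassium enolate of the methyl ketone attacks the carbon of CS2, deprotonation of the acidic β-oxodithioate drives the equilibrium, and on acidification the ortho OH adds to C=S and expels H2S to close the pyranone ring.

**Step 3**
Reactants: 5 5,7-bis(benzyloxy)-4-hydroxy-2H-chromene-2-thione
Product: 6 5,7-bis(benzyloxy)-2-(methylsulfanyl)-4H-chromen-4-one
Conditions: MeI (1.2 equiv), K2CO3 (1.5 equiv), acetone, reflux, 2 h
Reagents that add atoms: iodomethane, CI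
Why: SN2 alkylation of the ambident thione/enolate anion takes place at the soft sulfur and fixes the 4H-chromen-4-one tautomer.

**Step 4**
Reactants: 6 5,7-bis(benzyloxy)-2-(methylsulfanyl)-4H-chromen-4-one
Product: 8 5,7-bis(benzyloxy)-2-(methylsulfonyl)-4H-chromen-4-one, via racemic sulfoxide 7 (not isolated)
Conditions: mCPBA (2.5 equiv), CH2Cl2, 0 °C → rt, 12 h; aq NaHCO3 wash
Reagents that add atoms: 3-chloroperoxybenzoic acid, OOC(=O)c1cccc(Cl)c1
Why: Stepwise electrophilic S-oxidation (sulfide → sulfoxide → sulfone) spares the benzyl ethers and the electron-poor C2=C3 bond, and it is carried out before any prenyl alkene is present.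

**Step 5**
Reactants: 9 4-(benzyloxy)phenol
Product: 10 [4-(benzyloxy)phenoxy]tri(propan-2-yl)silane
Conditions: TIPSCl (1.1 equiv), imidazole (2.2 equiv), DMF, rt, 6 h
Reagents that add atoms: chlorotriisopropylsilane, CC(C)[Si](Cl)(C(C)C)C(C)C
Why: Imidazole-promoted O-silylation of the only free phenol gives an unambiguous, differentially protected hydroquinone.

**Step 6**
Reactants: 10 [4-(benzyloxy)phenoxy]tri(propan-2-yl)silane
Product: 11 4-{[tri(propan-2-yl)silyl]oxy}phenol
Conditions: H2 (1 atm), 10% Pd/C, EtOAc–EtOH, rt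
Reagents that add atoms: none
Why: Catalytic hydrogenolysis cleaves the benzylic C–O bond and leaves the aryl TIPS ether untouched.

**Step 7**
Reactants: 8 5,7-bis(benzyloxy)-2-(methylsulfonyl)-4H-chromen-4-one; 11 4-{[tri(propan-2-yl)silyl]oxy}phenol
Product: 13 5,7-bis(benzyloxy)-2-(4-{[tri(propan-2-yl)silyl]oxy}phenoxy)-4H-chromen-4-one, via sodium aryloxide 12 (not isolated)
Conditions: 11 (1.2 equiv), NaH (1.15 equiv), THF, 0 °C, 20 min; then 8, 0 °C → rt, 3 h; neutral work-up
Reagents that add atoms: none
Why: In this vinylogous addition–elimination (oxa-Michael addition at C2, then loss of methanesulfinate) the sulfone is an excellent leaving group on the β-carbon of the enone, and the bulky TIPS group resists silyl transfer to phenoxide.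

**Step 8**
Reactants: 13 5,7-bis(benzyloxy)-2-(4-{[tri(propan-2-yl)silyl]oxy}phenoxy)-4H-chromen-4-one
Product: 14 5,7-dihydroxy-2-(4-{[tri(propan-2-yl)silyl]oxy}phenoxy)-4H-chromen-4-one
Conditions: H2 (1 atm), 10% Pd/C, EtOAc–THF (no alcohol), rt, stopped at full conversion (TLC)
Reagents that add atoms: none
Why: Hydrogenolysis of both benzyl ethers at 1 atm is faster than reduction of the oxygen-substituted, cross-conjugated C2=C3 bond, and the silyl ether and the aryl–O–vinyl linkage are inert.

**Step 9**
Reactants: 14 5,7-dihydroxy-2-(4-{[tri(propan-2-yl)silyl]oxy}phenoxy)-4H-chromen-4-one; 15 1-bromo-3-methylbut-2-ene (prenyl bromide)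
Product: 16 5-hydroxy-7-[(3-methylbut-2-en-1-yl)oxy]-2-(4-{[tri(propan-2-yl)silyl]oxy}phenoxy)-4H-chromen-4-one
Conditions: 15 (1.1 equiv), K2CO3 (1.2 equiv), acetone, rt → 40 °C
Reagents that add atoms: none
Why: This Williamson etherification is regioselective because the 7-OH (a vinylogous acid, pKa about 7–8) is ionised and alkylated, the 5-OH is locked in a hydrogen bond to C4=O, and the 4'-oxygen is silylated.

**Step 10**
Reactants: 16 5-hydroxy-7-[(3-methylbut-2-en-1-yl)oxy]-2-(4-{[tri(propan-2-yl)silyl]oxy}phenoxy)-4H-chromen-4-one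
Product: 17 5-hydroxy-2-(4-hydroxyphenoxy)-7-[(3-methylbut-2-en-1-yl)oxy]-4H-chromen-4-one (target)
Conditions: TBAF (1.1 equiv), AcOH (1.2 equiv), THF, 0 °C, 30 min
Reagents that add atoms: none
Why: Fluoride-mediated desilylation buffered with AcOH is nearly neutral, so the acid-sensitive prenyl ether and the nucleophile-sensitive 2-aryloxychromone both survive.

## Compound list
1 | 2',4',6'-trihydroxyacetophenone | CC(=O)c1c(O)cc(O)cc1O | starting material
2 | 1-[2,4-bis(benzyloxy)-6-hydroxyphenyl]ethan-1-one | CC(=O)c1c(O)cc(OCc2ccccc2)cc1OCc1ccccc1 | intermediate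
3 | carbon disulfide | S=C=S | starting material
4 | 3-[2,4-bis(benzyloxy)-6-hydroxyphenyl]-3-oxopropanedithioic acid (present as its potassium salt, not isolated) | SC(=S)CC(=O)c1c(O)cc(OCc2ccccc2)cc1OCc1ccccc1 | intermediate
5 | 5,7-bis(benzyloxy)-4-hydroxy-2H-chromene-2-thione | S=c1cc(O)c2c(OCc3ccccc3)cc(OCc3ccccc3)cc2o1 | intermediate
6 | 5,7-bis(benzyloxy)-2-(methylsulfanyl)-4H-chromen-4-one | CSc1cc(=O)c2c(OCc3ccccc3)cc(OCc3ccccc3)cc2o1 | intermediate
7 | 5,7-bis(benzyloxy)-2-(methylsulfinyl)-4H-chromen-4-one (racemic at S, not isolated) | CS(=O)c1cc(=O)c2c(OCc3ccccc3)cc(OCc3ccccc3)cc2o1 | intermediate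
8 | 5,7-bis(benzyloxy)-2-(methylsulfonyl)-4H-chromen-4-one | CS(=O)(=O)c1cc(=O)c2c(OCc3ccccc3)cc(OCc3ccccc3)cc2o1 | intermediate
9 | 4-(benzyloxy)phenol | Oc1ccc(OCc2ccccc2)cc1 | starting material
10 | [4-(benzyloxy)phenoxy]tri(propan-2-yl)silane | CC(C)[Si](Oc1ccc(OCc2ccccc2)cc1)(C(C)C)C(C)C | intermediate
11 | 4-{[tri(propan-2-yl)silyl]oxy}phenol | CC(C)[Si](Oc1ccc(O)cc1)(C(C)C)C(C)C | intermediate
12 | sodium 4-{[tri(propan-2-yl)silyl]oxy}phenoxide (not isolated) | CC(C)[Si](Oc1ccc([O-])cc1)(C(C)C)C(C)C.[Na+] | intermediate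
13 | 5,7-bis(benzyloxy)-2-(4-{[tri(propan-2-yl)silyl]oxy}phenoxy)-4H-chromen-4-one | CC(C)[Si](Oc1ccc(Oc2cc(=O)c3c(OCc4ccccc4)cc(OCc4ccccc4)cc3o2)cc1)(C(C)C)C(C)C | intermediate
14 | 5,7-dihydroxy-2-(4-{[tri(propan-2-yl)silyl]oxy}phenoxy)-4H-chromen-4-one | CC(C)[Si](Oc1ccc(Oc2cc(=O)c3c(O)cc(O)cc3o2)cc1)(C(C)C)C(C)C | intermediate
15 | 1-bromo-3-methylbut-2-ene (prenyl bromide) | CC(C)=CCBr | starting material
16 | 5-hydroxy-7-[(3-methylbut-2-en-1-yl)oxy]-2-(4-{[tri(propan-2-yl)silyl]oxy}phenoxy)-4H-chromen-4-one | CC(C)=CCOc1cc(O)c2c(=O)cc(Oc3ccc(O[Si](C(C)C)(C(C)C)C(C)C)cc3)oc2c1 | intermediate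
17 | 5-hydroxy-2-(4-hydroxyphenoxy)-7-[(3-methylbut-2-en-1-yl)oxy]-4H-chromen-4-one | CC(C)=CCOc1cc(O)c2c(=O)cc(Oc3ccc(O)cc3)oc2c1 | target

## Summary
Total step count: 10. Longest linear sequence: 8 (steps 1–4 and 7–10). Steps 5–6 form a two-step side branch.

## Three steps most likely to fail, each with a fallback

**Step 2** (reversible addition of the hindered, electron-rich enolate to CS2, or incomplete cyclisation). The fallback sets out from 2 and comes back to the route at 6.
- Compound 2 is treated with NaH (3.2 equiv) and CS2 (3) in THF–DMF at 0 °C.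
- The dithiolate is trapped in situ with MeI (2.0 equiv). This irreversible double S-alkylation pulls the C–C bond-forming equilibrium forward.
- The product isolated is the α-oxoketene dithioacetal 1-[2,4-bis(benzyloxy)-6-hydroxyphenyl]-3,3-bis(methylsulfanyl)prop-2-en-1-one F1.
- Warming with K2CO3 in DMF (80 °C) lets the ortho phenoxide close the ring by intramolecular oxa-Michael addition and elimination of methanethiol, giving 6 directly. Thione 5 and step 3 are bypassed.

**Step 7** (silyl transfer or cleavage by the phenoxide, giving hydroquinone-derived mixtures). The fallback sets out from 8 and comes back to the route at 17.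
- The silyl strategy is dropped. The sodium salt of 4-(benzyloxy)phenol 9 (NaH, THF, 0 °C → rt) displaces the sulfone to give 5,7-bis(benzyloxy)-2-[4-(benzyloxy)phenoxy]-4H-chromen-4-one F2.
- Global hydrogenolysis (H2, Pd/C, EtOAc–THF) gives 5,7-dihydroxy-2-(4-hydroxyphenoxy)-4H-chromen-4-one F3.
- The prenyl group is then introduced under acidity control with 15 (1.0 equiv) and KHCO3 (1.1 equiv) in DMF at rt.
- Only the 7-OH (pKa about 7–8) is ionised, and not the isolated 4'-phenol (pKa about 10) or the chelated 5-OH. This gives 17 directly.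

**Step 8** (over-reduction of C2=C3, or catalyst poisoning by sulfur traces). The fallback sets out from 13 and comes back to the route at 14.
- The reductive deprotection is replaced by a non-reductive Lewis-acid dealkylation: BCl3 (3 equiv) and pentamethylbenzene (6 equiv) in CH2Cl2 at −78 °C.
- Chelation to C4=O speeds cleavage of the 5-OBn group, and the arene scavenges the benzyl cations.
- The enone cannot be reduced, and the aryl TIPS ether and the aryl–O–vinyl bond are retained. This fallback makes no new compound F0.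

## Further compounds
F1 | step 2 | 1-[2,4-bis(benzyloxy)-6-hydroxyphenyl]-3,3-bis(methylsulfanyl)prop-2-en-1-one | CSC(SC)=CC(=O)c1c(O)cc(OCc2ccccc2)cc1OCc1ccccc1
F2 | step 7 | 5,7-bis(benzyloxy)-2-[4-(benzyloxy)phenoxy]-4H-chromen-4-one | O=c1cc(Oc2ccc(OCc3ccccc3)cc2)oc2cc(OCc3ccccc3)cc(OCc3ccccc3)c12
F3 | step 7 | 5,7-dihydroxy-2-(4-hydroxyphenoxy)-4H-chromen-4-one | O=c1cc(Oc2ccc(O)cc2)oc2cc(O)cc(O)c12
F0 | step 8 | none | none
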